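**Retrosynthetic overview**
- The target is a tridepside with no stereocentre: ring A (2-hydroxy-4,5-dimethoxy-6-methylbenzoyl) is esterified to the C4 oxygen of ring B (an orsellinate), which is esterified to the C4 oxygen of ring C (orsellinic acid).
- The strategy rests on ring A. Counted from its carbonyl-bearing carbon C1, oxygen sits on C2 and C4 (a 1,3-pair), and the C5 methoxy and C6 methyl are neighbours. Ring A is therefore the dehydrogenated form of a cyclohexane-1,3-dione whose C1, C2 and ester carbon come from dimethyl malonate and whose C3 to C6 come from 3-methoxypent-3-en-2-one (bonds C1–C6 and C2–C3).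
- The ring A–ring B ester is made while ring A is still saturated: the beta-keto ester loses methanol thermally to an acylketene, which the ring B C4 phenol of benzyl lecanorate captures. The ring B–ring C ester comes from acylation of benzyl orsellinate with a silyl-protected orsellinoyl chloride.
- The enone is made by Horner–Wadsworth–Emmons olefination of a methoxy ketophosphonate, which fixes the position of the methoxy group without relying on the regiochemistry of a ketone enolisation.
- Ring order: rings B and C are bought as orsellinic acid; ring A is closed in step 3, attached in step 8, aromatised in step 9, methylated at C4–O in step 10 and the benzyl ester is removed in step 11.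

Key step: step 3

Remark: compound 2 is racemic, and the stereodescriptors in 7, 8, 15, 16 and 17 show the relative configuration of racemates; these centres are erased in step 9. The diazo phosphonate 1 and orsellinic acid 9 are taken as bought.

**Route**

Step 1
Reactants: 1 dimethyl (1-diazo-2-oxopropyl)phosphonate
Product: 2 dimethyl (1-methoxy-2-oxopropyl)phosphonate (racemic)
Conditions: MeOH (5 equiv), Rh2(OAc)4 (1 mol%), PhH, reflux
Reagents that add atoms: methanol, CO
Why: Dirhodium carbenoid O–H insertion: the electrophilic carbenoid formed on loss of nitrogen should insert into the methanol O–H bond faster than it rearranges, which places the methoxy group on the phosphonate carbon; the new stereocentre is racemic and disappears in step 2.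

Step 2
Reactants: 2 dimethyl (1-methoxy-2-oxopropyl)phosphonate; 3 acetaldehyde
Product: 4 (Z)-3-methoxypent-3-en-2-one
Conditions: NaH, THF, 0 °C; then MeCHO (3 equiv), 0 °C to rt; careful distillation
Reagents that add atoms: none
Why: Horner–Wadsworth–Emmons olefination: the stabilised phosphonate anion adds to acetaldehyde and the adduct collapses to the enone, with the Z enol ether (methyl trans to acetyl) expected to predominate; any E isomer converges to the same product in step 3.

Step 3
Reactants: 4 (Z)-3-methoxypent-3-en-2-one; 5 dimethyl malonate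
Product: 8 racemic all-trans methyl 5-methoxy-6-methyl-2,4-dioxocyclohexane-1-carboxylate (drawn enantiomer 1S,5R,6S), via Michael adduct 6 (not isolated), via sodium enolate 7 (not isolated)
Conditions: NaOMe (1.1 equiv), MeOH, 0 °C to reflux; then cold 1 M HCl
Reagents that add atoms: none
Why: Methoxide deprotonates 5, the malonate anion adds to C4 of the enone (the methyl-bearing carbon, future ring A C6) to give adduct 6, proton exchange moves the charge to the acetyl methyl, and that enolate attacks one malonate ester in a Claisen condensation, so the C1–C6 and C2–C3 bonds and the ring form in one flask and the acidic dione leaves the equilibria as its sodium enolate 7. The closest known reaction type is the malonate–enone Michael–Claisen annulation that converts alk-3-en-2-ones into alkyl 6-alkyl-2,4-dioxocyclohexanecarboxylates. The ring closes in the 6-(enolexo)-exo-trig mode. The stereocentres C1, C5 and C6 are set under thermodynamic control: C1 and C5 are enolisable carbons on either side of the fixed C6, so both epimerise until ester, methyl and methoxy are all equatorial (C1/C6 trans, C5/C6 trans), as a racemate because nothing chiral is present. The step needs 1,4- rather than 1,2-addition, which the soft stabilised malonate anion and the reversibility of its carbonyl addition secure, and it needs closure from the acetyl methyl, which is the only enolate of 6 that can reach an ester carbonyl through a six-membered transition state (the methoxy-bearing enolate could only form a four-membered ring).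

Step 4
Reactants: 9 orsellinic acid
Product: 10 benzyl orsellinate (benzyl 2,4-dihydroxy-6-methylbenzoate)
Conditions: BnBr (1.05 equiv), KHCO3, DMF, rt
Reagents that add atoms: benzyl bromide, BrCc1ccccc1
Why: Carboxylate alkylation (SN2): KHCO3 ionises only the carboxylic acid, so benzyl bromide should esterify it and leave both phenols free, and room temperature avoids decarboxylation of the salicylic-type acid.

Step 5
Reactants: 9 orsellinic acid
Product: 11 tert-butyldimethylsilyl 2,4-bis[(tert-butyldimethylsilyl)oxy]-6-methylbenzoate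
Conditions: TBSCl (3.5 equiv), imidazole, DMAP (cat.), DMF, rt to 40 °C
Reagents that add atoms: tert-butyldimethylsilyl chloride, CC(C)(C)[Si](C)(C)Cl
Why: Imidazole-promoted silyl transfer should cap both phenols and the acid in one operation; the silyl ester serves as the latent acid chloride for step 6.

Step 6
Reactants: 11 tert-butyldimethylsilyl 2,4-bis[(tert-butyldimethylsilyl)oxy]-6-methylbenzoate; 10 benzyl orsellinate
Product: 13 benzyl 4-({2,4-bis[(tert-butyldimethylsilyl)oxy]-6-methylbenzoyl}oxy)-2-hydroxy-6-methylbenzoate, via acid chloride 12 (not isolated)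
Conditions: (COCl)2, DMF (cat.), CH2Cl2, 0 °C to rt; evaporation; then 10, Et3N, DMAP (cat.), CH2Cl2, 0 °C to rt
Reagents that add atoms: none
Why: The Vilsmeier chloride from oxalyl chloride and DMF converts the silyl ester into the acid chloride under neutral conditions, and DMAP-catalysed acylation should then take place at the C4 hydroxyl of 10, because the C2 hydroxyl is held in a hydrogen bond to the ester carbonyl and is flanked by it.

Step 7
Reactants: 13 benzyl 4-({2,4-bis[(tert-butyldimethylsilyl)oxy]-6-methylbenzoyl}oxy)-2-hydroxy-6-methylbenzoate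
Product: 14 benzyl lecanorate (benzyl 4-[(2,4-dihydroxy-6-methylbenzoyl)oxy]-2-hydroxy-6-methylbenzoate)
Conditions: HF·pyridine, THF, 0 °C to rt
Reagents that add atoms: none
Why: Fluoride-mediated desilylation under buffered, weakly acidic conditions should cleave both aryl silyl ethers without forming a free phenoxide that could open the depside ester; the benzyl ester is inert.

Step 8
Reactants: 8 racemic all-trans methyl 5-methoxy-6-methyl-2,4-dioxocyclohexane-1-carboxylate; 14 benzyl lecanorate
Product: 16 benzyl 2-hydroxy-4-{[2-hydroxy-4-({[5-methoxy-6-methyl-2,4-dioxocyclohexyl]carbonyl}oxy)-6-methylbenzoyl]oxy}-6-methylbenzoate (racemic; ring A all-trans), via acylketene 15 (not isolated)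
Conditions: 8 (1.5 equiv) added slowly to 14 in xylene, 135 °C, N2 sweep through 4 Å MS to remove MeOH
Reagents that add atoms: none
Why: Thermal transesterification of a beta-keto ester through an alpha-oxoketene: the enol of 8 loses methanol in a six-centre step and the ketene should be captured by the most accessible hydroxyl of 14, the ring B C4 phenol (both C2 phenols are hydrogen-bonded to ester carbonyls and hindered), while removal of methanol drives the exchange and C1 re-forms as the equatorial epimer.

Step 9
Reactants: 16 benzyl 2-hydroxy-4-{[2-hydroxy-4-({[5-methoxy-6-methyl-2,4-dioxocyclohexyl]carbonyl}oxy)-6-methylbenzoyl]oxy}-6-methylbenzoate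
Product: 19 benzyl 4-{[4-({2,4-dihydroxy-5-methoxy-6-methylbenzoyl}oxy)-2-hydroxy-6-methylbenzoyl]oxy}-2-hydroxy-6-methylbenzoate, via silyl dienol ether 17 (not isolated), via tetrasilyl arene 18 (not isolated)
Conditions: TMSOTf (5 equiv), Et3N (6 equiv), CH2Cl2, 0 °C; pentane, filtration, evaporation; DDQ (1.1 equiv), PhH, rt; then 1 M HCl, THF, 0 °C
Reagents that add atoms: none
Why: Silyl enol ether formation followed by DDQ dehydrogenation of a cyclohexa-1,3-diene: hydride abstraction from C6 gives a cation stabilised by the two silyloxy groups, loss of the C5 proton should aromatise ring A with the C5 methoxy retained because no protic acid is present to ionise it, and dilute acid then removes the four trimethylsilyl groups; the three stereocentres are erased here.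

Step 10
Reactants: 19 benzyl 4-{[4-({2,4-dihydroxy-5-methoxy-6-methylbenzoyl}oxy)-2-hydroxy-6-methylbenzoyl]oxy}-2-hydroxy-6-methylbenzoate
Product: 20 benzyl 2-hydroxy-4-{[2-hydroxy-4-({2-hydroxy-4,5-dimethoxy-6-methylbenzoyl}oxy)-6-methylbenzoyl]oxy}-6-methylbenzoate
Conditions: MeI (1.1 equiv), K2CO3 (1.1 equiv), acetone, rt
Reagents that add atoms: iodomethane, CI
Why: Williamson ether synthesis: one equivalent of K2CO3 should ionise only the ring A C4 phenol, which is para to the ester carbonyl and the only hydroxyl not held in a six-membered hydrogen bond, so it alone is methylated.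

Step 11
Reactants: 20 benzyl 2-hydroxy-4-{[2-hydroxy-4-({2-hydroxy-4,5-dimethoxy-6-methylbenzoyl}oxy)-6-methylbenzoyl]oxy}-6-methylbenzoate
Product: 21 2-hydroxy-4-{[2-hydroxy-4-({2-hydroxy-4,5-dimethoxy-6-methylbenzoyl}oxy)-6-methylbenzoyl]oxy}-6-methylbenzoic acid (CNP0139469.0)
Conditions: H2 (1 atm), 10% Pd/C, EtOAc, rt
Reagents that add atoms: none
Why: Hydrogenolysis of the benzyl ester over palladium should leave the aryl esters, aryl methyl ethers and arene rings untouched at room temperature, and the absence of heat keeps the salicylic-type acid from decarboxylating.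

**Compound list**
1 | dimethyl (1-diazo-2-oxopropyl)phosphonate | CC(=O)C(=[N+]=[N-])P(=O)(OC)OC | starting material
2 | dimethyl (1-methoxy-2-oxopropyl)phosphonate (racemic) | COC(C(C)=O)P(=O)(OC)OC | intermediate
3 | acetaldehyde | CC=O | starting material
4 | (Z)-3-methoxypent-3-en-2-one | C/C=C(\OC)C(C)=O | intermediate
5 | dimethyl malonate | COC(=O)CC(=O)OC | starting material
6 | dimethyl 2-(3-methoxy-4-oxopentan-2-yl)propanedioate (Michael adduct, diastereomer mixture, not isolated) | COC(=O)C(C(=O)OC)C(C)C(OC)C(C)=O | intermediate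
7 | sodium 6-methoxy-4-(methoxycarbonyl)-5-methyl-3-oxocyclohex-1-en-1-olate (sodium enolate of 8, racemic all-trans, not isolated) | COC(=O)[C@@H]1C(=O)C=C([O-])[C@H](OC)[C@H]1C.[Na+] | intermediate
8 | methyl 5-methoxy-6-methyl-2,4-dioxocyclohexane-1-carboxylate (racemic, all-trans; drawn 1S,5R,6S) | COC(=O)[C@@H]1C(=O)CC(=O)[C@H](OC)[C@H]1C | intermediate
9 | orsellinic acid (2,4-dihydroxy-6-methylbenzoic acid) | Cc1cc(O)cc(O)c1C(=O)O | starting material
10 | benzyl orsellinate | Cc1cc(O)cc(O)c1C(=O)OCc1ccccc1 | intermediate
11 | tert-butyldimethylsilyl 2,4-bis[(tert-butyldimethylsilyl)oxy]-6-methylbenzoate | Cc1cc(O[Si](C)(C)C(C)(C)C)cc(O[Si](C)(C)C(C)(C)C)c1C(=O)O[Si](C)(C)C(C)(C)C | intermediate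
12 | 2,4-bis[(tert-butyldimethylsilyl)oxy]-6-methylbenzoyl chloride (not isolated) | Cc1cc(O[Si](C)(C)C(C)(C)C)cc(O[Si](C)(C)C(C)(C)C)c1C(Cl)=O | intermediate
13 | benzyl 4-({2,4-bis[(tert-butyldimethylsilyl)oxy]-6-methylbenzoyl}oxy)-2-hydroxy-6-methylbenzoate | Cc1cc(O[Si](C)(C)C(C)(C)C)cc(O[Si](C)(C)C(C)(C)C)c1C(=O)Oc1cc(C)c(C(=O)OCc2ccccc2)c(O)c1 | intermediate
14 | benzyl lecanorate (benzyl 4-[(2,4-dihydroxy-6-methylbenzoyl)oxy]-2-hydroxy-6-methylbenzoate) | Cc1cc(O)cc(O)c1C(=O)Oc1cc(C)c(C(=O)OCc2ccccc2)c(O)c1 | intermediate
15 | trans-4-methoxy-5-methyl-6-(oxomethylidene)cyclohexane-1,3-dione (acylketene, racemic, not isolated) | O=C=C1C(=O)CC(=O)[C@H](OC)[C@H]1C | intermediate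
16 | benzyl 2-hydroxy-4-{[2-hydroxy-4-({[5-methoxy-6-methyl-2,4-dioxocyclohexyl]carbonyl}oxy)-6-methylbenzoyl]oxy}-6-methylbenzoate (racemic, ring A all-trans) | O=C(Oc1cc(C)c(C(=O)Oc2cc(C)c(C(=O)OCc3ccccc3)c(O)c2)c(O)c1)[C@@H]1C(=O)CC(=O)[C@H](OC)[C@H]1C | intermediate
17 | benzyl 4-{[4-({[5-methoxy-6-methyl-2,4-bis(trimethylsilyloxy)cyclohexa-1,3-dien-1-yl]carbonyl}oxy)-6-methyl-2-(trimethylsilyloxy)benzoyl]oxy}-6-methyl-2-(trimethylsilyloxy)benzoate (racemic, C5/C6 trans, not isolated) | O=C(Oc1cc(C)c(C(=O)Oc2cc(C)c(C(=O)OCc3ccccc3)c(O[Si](C)(C)C)c2)c(O[Si](C)(C)C)c1)C1=C(O[Si](C)(C)C)C=C(O[Si](C)(C)C)[C@H](OC)[C@H]1C | intermediate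
18 | benzyl 4-{[4-({5-methoxy-6-methyl-2,4-bis(trimethylsilyloxy)benzoyl}oxy)-6-methyl-2-(trimethylsilyloxy)benzoyl]oxy}-6-methyl-2-(trimethylsilyloxy)benzoate (not isolated) | COc1c(O[Si](C)(C)C)cc(O[Si](C)(C)C)c(C(=O)Oc2cc(C)c(C(=O)Oc3cc(C)c(C(=O)OCc4ccccc4)c(O[Si](C)(C)C)c3)c(O[Si](C)(C)C)c2)c1C | intermediate
19 | benzyl 4-{[4-({2,4-dihydroxy-5-methoxy-6-methylbenzoyl}oxy)-2-hydroxy-6-methylbenzoyl]oxy}-2-hydroxy-6-methylbenzoate | COc1c(O)cc(O)c(C(=O)Oc2cc(C)c(C(=O)Oc3cc(C)c(C(=O)OCc4ccccc4)c(O)c3)c(O)c2)c1C | intermediate
20 | benzyl 2-hydroxy-4-{[2-hydroxy-4-({2-hydroxy-4,5-dimethoxy-6-methylbenzoyl}oxy)-6-methylbenzoyl]oxy}-6-methylbenzoate | COc1cc(O)c(C(=O)Oc2cc(C)c(C(=O)Oc3cc(C)c(C(=O)OCc4ccccc4)c(O)c3)c(O)c2)c(C)c1OC | intermediate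
21 | 2-hydroxy-4-{[2-hydroxy-4-({2-hydroxy-4,5-dimethoxy-6-methylbenzoyl}oxy)-6-methylbenzoyl]oxy}-6-methylbenzoic acid (CNP0139469.0) | COc1cc(O)c(C(=O)Oc2cc(C)c(C(=O)Oc3cc(C)c(C(=O)O)c(O)c3)c(O)c2)c(C)c1OC | target

**Step count**
Total: 11 steps. Longest linear sequence: 7 steps (steps 1, 2, 3, 8, 9, 10, 11 from compound 1; equally steps 5, 6, 7, 8, 9, 10, 11 from orsellinic acid).

**Steps most likely to fail**

1. Step 8 (ester exchange through the acylketene). Ketene formation from the methyl ester may be too slow at a temperature the C5 methoxy tolerates, the ketene may be captured by the enolic hydroxyl of another dione molecule and oligomerise, or acylation may spread to the chelated phenols.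
Fallback, setting out from 8 and coming back at 21, with 14 taken from step 7: ring A is aromatised first and joined by a classical depside acylation. Bromination–dehydrobromination of 8 (Br2, DMF, 0 °C, then 80 °C), as known for alkyl dihydroresorcylates, would pass through methyl 3-bromo-5-methoxy-6-methyl-2,4-dioxocyclohexane-1-carboxylate F1 and give methyl 2,4-dihydroxy-5-methoxy-6-methylbenzoate F2. MeI and K2CO3 in acetone would methylate the unchelated C4 hydroxyl to methyl 2-hydroxy-4,5-dimethoxy-6-methylbenzoate F3. BnBr, K2CO3, DMF at 60 °C would give methyl 2-(benzyloxy)-4,5-dimethoxy-6-methylbenzoate F4, and KOH in aqueous DMSO at 100 °C followed by HCl would give 2-(benzyloxy)-4,5-dimethoxy-6-methylbenzoic acid F5. Trifluoroacetic anhydride in toluene at rt would convert F5 into 2-(benzyloxy)-4,5-dimethoxy-6-methylbenzoic trifluoroacetic anhydride F6, which would acylate the ring B C4 phenol of 14 to give benzyl 4-{[4-({2-(benzyloxy)-4,5-dimethoxy-6-methylbenzoyl}oxy)-2-hydroxy-6-methylbenzoyl]oxy}-2-hydroxy-6-methylbenzoate F7. Hydrogenolysis (H2, Pd/C, EtOAc, rt) would remove both benzyl groups and give 21.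

2. Step 9 (silylation and DDQ aromatisation). Silylation of the second enol may be incomplete, the Lewis-acidic silyl triflate may ionise the C5 methoxy so that methanol is lost in place of hydrogen, or the aryl beta-keto ester may fragment to the ketene under the amine base.
Fallback, setting out from 16 and coming back at 19: dehydrogenation by halogenation and elimination without silylation or hydride abstraction. NBS (1 equiv) in CH2Cl2 at 0 °C would brominate C3 of the enolised dione to give benzyl 4-{[4-({[3-bromo-5-methoxy-6-methyl-2,4-dioxocyclohexyl]carbonyl}oxy)-2-hydroxy-6-methylbenzoyl]oxy}-2-hydroxy-6-methylbenzoate F8. Warming in DMF at 60 °C would then expel HBr by a vinylogous elimination, in which bromide leaves far more readily than the C5 methoxy, and give 19.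

3. Step 3 (Michael–Claisen annulation). Conjugate addition to the beta-substituted, alpha-oxygenated enone may be sluggish, so that base-induced self-condensation of the enone takes over.
Fallback, setting out from 5 and 3 and coming back at 6: the polarity of the conjugate addition is reversed so that the same adduct forms through its C5–C6 bond. Knoevenagel condensation of 5 with 3 (Ac2O, 100 °C) would give dimethyl 2-ethylidenepropanedioate F9, a much stronger acceptor than 4. Methoxyacetone (COCC(C)=O) with catalytic pyrrolidine in CHCl3 at rt would form the more substituted enamine 1-(1-methoxyprop-1-en-2-yl)pyrrolidine F10, which would add through its methoxy-bearing carbon to F9 and hydrolyse to 6. NaOMe in MeOH would then close 6 to 7 and 8 as in step 3.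

**Further compounds**
F1 | step 8 | methyl 3-bromo-5-methoxy-6-methyl-2,4-dioxocyclohexane-1-carboxylate (racemic, C3 epimers) | COC(=O)[C@@H]1C(=O)C(Br)C(=O)[C@H](OC)[C@H]1C
F2 | step 8 | methyl 2,4-dihydroxy-5-methoxy-6-methylbenzoate | COC(=O)c1c(O)cc(O)c(OC)c1C
F3 | step 8 | methyl 2-hydroxy-4,5-dimethoxy-6-methylbenzoate | COC(=O)c1c(O)cc(OC)c(OC)c1C
F4 | step 8 | methyl 2-(benzyloxy)-4,5-dimethoxy-6-methylbenzoate | COC(=O)c1c(OCc2ccccc2)cc(OC)c(OC)c1C
F5 | step 8 | 2-(benzyloxy)-4,5-dimethoxy-6-methylbenzoic acid | OC(=O)c1c(OCc2ccccc2)cc(OC)c(OC)c1C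
F6 | step 8 | 2-(benzyloxy)-4,5-dimethoxy-6-methylbenzoic trifluoroacetic anhydride | COc1cc(OCc2ccccc2)c(C(=O)OC(=O)C(F)(F)F)c(C)c1OC
F7 | step 8 | benzyl 4-{[4-({2-(benzyloxy)-4,5-dimethoxy-6-methylbenzoyl}oxy)-2-hydroxy-6-methylbenzoyl]oxy}-2-hydroxy-6-methylbenzoate | COc1cc(OCc2ccccc2)c(C(=O)Oc2cc(C)c(C(=O)Oc3cc(C)c(C(=O)OCc4ccccc4)c(O)c3)c(O)c2)c(C)c1OC
F8 | step 9 | benzyl 4-{[4-({[3-bromo-5-methoxy-6-methyl-2,4-dioxocyclohexyl]carbonyl}oxy)-2-hydroxy-6-methylbenzoyl]oxy}-2-hydroxy-6-methylbenzoate (racemic, C3 epimers) | O=C(Oc1cc(C)c(C(=O)Oc2cc(C)c(C(=O)OCc3ccccc3)c(O)c2)c(O)c1)[C@@H]1C(=O)C(Br)C(=O)[C@H](OC)[C@H]1C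
F9 | step 3 | dimethyl 2-ethylidenepropanedioate | CC=C(C(=O)OC)C(=O)OC
F10 | step 3 | 1-(1-methoxyprop-1-en-2-yl)pyrrolidine (alkene geometry not defined) | COC=C(C)N1CCCC1
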